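**Retrosynthetic overview**
1. Feature: in the benzo ring of the aromatic chromone (C4a', C5', C6', C7', C8', C8a') the ether oxygen O8 sits on C6' beside the C7' methoxy group. This ring is cut at C6'–C7' and C5'–C4a'.
2. Key disconnection: the benzo ring comes from an ethynyl ether on O2 of a D-mannoside and the 3-methoxy-2-pyranone ring fused to a kojic-acid-derived 4-pyranone, with loss of CO2. The hindered C8–O–aryl bond is never made at carbon.
3. Sugar C2, C3 and C4 become C8, C7 and C6. Ferrier carbocyclisation closes C4a–C8a, and a hydroxyl-directed reduction sets C5.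
4. The second 4-pyranone is annulated last on the C8a ketone: C4a–C4 by aldol addition of 5-phenylpent-2-ynal, O1–C2 by 6-endo closure.
5. Ring order: 4-pyranone of kojic acid, fused 2-pyranone, benzo ring, carbocycle, second 4-pyranone.

Key step: step 12

Remark: primed locants belong to the aromatic chromone and plain locants to the tetrahydrochromone. Sugar C1–C6 become C8a, C8, C7, C6, C5, C4a. BDA = (2S,3S)-2,3-dimethoxybutane-2,3-diyl bridging two oxygens, TBDPS = tert-butyldiphenylsilyl, TBS = tert-butyldimethylsilyl, Ar = 7-methoxy-4-oxo-2-(2-phenylethyl)-4H-chromen-6-yl. The alkene of 15, the bridgeheads of 23 and the two new centres of 36 are left undefined because all are erased later.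

**Step 1**
Reactants: 1 methyl α-D-mannopyranoside
Product: 2 methyl 3,4-O-BDA-α-D-mannopyranoside
Conditions: butane-2,3-dione, HC(OMe)3, CSA (cat.), MeOH, reflux
Reagents that add atoms: butane-2,3-dione CC(=O)C(C)=O; trimethyl orthoformate COC(OC)OC
Why: Acid-catalysed butane-2,3-diacetal formation picks the only trans-diequatorial diol (O3/O4), the anomeric effect sets both new acetal centres (S,S, methoxy groups axial), and this rigid acetal next to O2 cannot migrate to the O2 alkoxide in step 3 as a silyl ether would.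

**Step 2**
Reactants: 2 methyl 3,4-O-BDA-α-D-mannopyranoside
Product: 3 methyl 6-O-TBDPS-3,4-O-BDA-α-D-mannopyranoside (O2–H free)
Conditions: TBDPSCl, imidazole, DMF, 0 °C
Reagents that add atoms: tert-butyl(chloro)diphenylsilane CC(C)(C)[Si](Cl)(c1ccccc1)c1ccccc1
Why: Steric differentiation in silyl ether formation lets the bulky chlorosilane take the primary O6–H and leave the axial, flanked O2–H free.

**Step 3**
Reactants: 3 methyl 6-O-TBDPS-3,4-O-BDA-α-D-mannopyranoside; 4 trichloroethylene
Product: 6 methyl 2-O-[(E)-1,2-dichlorovinyl]-6-O-TBDPS-3,4-O-BDA-α-D-mannopyranoside, via dichloroacetylene 5 (not isolated)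
Conditions: KH, THF, 0 °C; then 4, −50 °C to rt
Reagents that add atoms: none
Why: In this base-mediated O-dichlorovinylation the potassium alkoxide adds anti to 5, which 4 releases by loss of HCl, to give the E ether, and because only the O–H bond reacts the sugar C2 configuration (future C8) is retained.

**Step 4**
Reactants: 6 methyl 2-O-[(E)-1,2-dichlorovinyl]-6-O-TBDPS-3,4-O-BDA-α-D-mannopyranoside
Product: 9 methyl 2-O-ethynyl-6-O-TBDPS-3,4-O-BDA-α-D-mannopyranoside, via chloroethynyl ether 7 (not isolated), via lithium alkoxyacetylide 8 (not isolated)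
Conditions: n-BuLi (2.3 equiv), THF, −78 to −40 °C; H2O, −78 °C; chromatography on Et3N-deactivated silica, storage cold
Reagents that add atoms: none
Why: Elimination of HCl by n-BuLi, chlorine–lithium exchange on 7 and protonation of 8 form the standard dichlorovinyl ether route to terminal ynol ethers, and acetal, glycoside and silyl ether are inert to n-BuLi at low temperature.

**Step 5**
Reactants: 10 kojic acid
Product: 11 5-(benzyloxy)-2-(hydroxymethyl)-4H-pyran-4-one
Conditions: BnBr, K2CO3, DMF, 60 °C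
Reagents that add atoms: benzyl bromide BrCc1ccccc1
Why: This Williamson ether synthesis takes place on the acidic enolic 5-OH, which carbonate deprotonates while the primary alcohol stays neutral.

**Step 6**
Reactants: 11 5-(benzyloxy)-2-(hydroxymethyl)-4H-pyran-4-one
Product: 12 5-(benzyloxy)-4-oxo-4H-pyran-2-carbaldehyde
Conditions: MnO2 (activated), CH2Cl2, rt
Reagents that add atoms: none
Why: MnO2 oxidation is selective for the allylic-type carbinol on the pyranone and stops at the aldehyde.

**Step 7**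
Reactants: 12 5-(benzyloxy)-4-oxo-4H-pyran-2-carbaldehyde; 13 benzyltriphenylphosphonium bromide
Product: 15 5-(benzyloxy)-2-(2-phenylethenyl)-4H-pyran-4-one (E/Z mixture), via benzylidenetriphenylphosphorane 14 (not isolated)
Conditions: 13, KOt-Bu, THF, 0 °C; then 12, 0 °C to rt
Reagents that add atoms: none
Why: Wittig olefination of the reactive heteroaryl aldehyde with the semi-stabilised ylide 14 should proceed readily, and the alkene geometry does not matter because the double bond is saturated in step 8.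

**Step 8**
Reactants: 15 5-(benzyloxy)-2-(2-phenylethenyl)-4H-pyran-4-one
Product: 16 5-hydroxy-2-(2-phenylethyl)-4H-pyran-4-one
Conditions: H2 (1 bar), 10% Pd/C, EtOAc–MeOH, rt
Reagents that add atoms: none
Why: Catalytic hydrogenation saturates the styryl double bond and hydrogenolyses the benzyl ether in one operation, while the vinylogous-ester double bonds of the 4-pyranone are reduced much more slowly.

**Step 9**
Reactants: 16 5-hydroxy-2-(2-phenylethyl)-4H-pyran-4-one; 17 formaldehyde
Product: 18 3-hydroxy-2-(hydroxymethyl)-6-(2-phenylethyl)-4H-pyran-4-one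
Conditions: aq. HCHO, NaOH (1.1 equiv), H2O–MeOH, rt; then HCl to pH 2
Reagents that add atoms: none
Why: Base-mediated hydroxymethylation (Lederer–Manasse-type aldol addition) occurs at the only free carbon ortho to the enolate oxygen, as it does with kojic acid itself.

**Step 10**
Reactants: 18 3-hydroxy-2-(hydroxymethyl)-6-(2-phenylethyl)-4H-pyran-4-one
Product: 19 3-hydroxy-4-oxo-6-(2-phenylethyl)-4H-pyran-2-carbaldehyde
Conditions: MnO2 (activated), 1,4-dioxane, rt
Reagents that add atoms: none
Why: MnO2 oxidises this heteroaryl carbinol as it does ortho-hydroxybenzyl alcohols, and the hydrogen bond from the neighbouring hydroxyl group stabilises the aldehyde against further oxidation.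

**Step 11**
Reactants: 19 3-hydroxy-4-oxo-6-(2-phenylethyl)-4H-pyran-2-carbaldehyde; 20 methoxyacetyl chloride
Product: 22 3-methoxy-6-(2-phenylethyl)pyrano[3,2-b]pyran-2,8-dione, via O-methoxyacetyl ester 21 (not isolated)
Conditions: 20, Et3N, CH2Cl2, 0 °C to rt; then DBU (cat.), 4 Å MS, 40 °C
Reagents that add atoms: none
Why: In this Perkin-type coumarin synthesis transferred to the hydroxypyranone, O-acylation gives 21, its ester enolate (also reachable from methoxyketene and the enolate oxygen) adds to the adjacent electrophilic aldehyde, and dehydration gives the conjugated 3-methoxy-2-pyranone ring.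

**Step 12**
Reactants: 9 methyl 2-O-ethynyl-6-O-TBDPS-3,4-O-BDA-α-D-mannopyranoside; 22 3-methoxy-6-(2-phenylethyl)pyrano[3,2-b]pyran-2,8-dione
Product: 24 methyl 2-O-Ar-6-O-TBDPS-3,4-O-BDA-α-D-mannopyranoside, via bridged lactone 23 (not isolated)
Conditions: 22 (1.5 equiv), 2,6-di-tert-butylpyridine (5 mol %), CH2Cl2, 10 kbar, 30 °C; then 1 bar, 45 °C
Reagents that add atoms: none
Why: This is the known pyranone-to-arene sequence, an inverse-electron-demand Diels–Alder reaction of a 2-pyranone with an alkynyl ether followed by retro-[4+2] loss of CO2, in which the nucleophilic terminal carbon of 9 bonds to C8a of 22 (the oxygen-bearing δ-carbon of the dienoate, future C4a') and the oxygen-bearing carbon closes onto the methoxy carbon C3 (future C7') to give the 2-oxabicyclo[2.2.2]octadienone 23. The six-membered carbocycle is closed by an intermolecular suprafacial [4+2] addition that forms C5'–C4a' and C6'–C7' in one step, and 23 aromatises by cycloreversion, so the benzo ring appears with O8 already on C6'. The product gains no stereocentre, because the two bridgeheads of 23 vanish with CO2 and sugar C2 is untouched since its C–O bond is never broken. The selectivity needed is regiochemical and rests on the lactone carbonyl, which makes C8a the electrophilic terminus; the C8 carbonyl and the C3 methoxy group pull the other way, so this bias is modest, but the C8 carbonyl is tied up as a vinylogous ester by O5, and Lewis acids and protic media that would bind and strengthen it are kept out. Pressure replaces heat because the cycloaddition has a strongly negative activation volume while the retro-ene fragmentation of the secondary ynol ether has a positive one, and that fragmentation is further slowed by the electron-withdrawing C–O bonds that flank sugar C2.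

**Step 13**
Reactants: 24 methyl 2-O-Ar-6-O-TBDPS-3,4-O-BDA-α-D-mannopyranoside
Product: 25 methyl 2-O-Ar-3,4-O-BDA-α-D-mannopyranoside (O6–H free)
Conditions: TBAF, AcOH, THF, 0 °C to rt
Reagents that add atoms: none
Why: Fluoride-mediated desilylation frees O6–H, and buffering with AcOH keeps the medium from deprotonating the CH2 next to C2' or opening the chromone.

**Step 14**
Reactants: 25 methyl 2-O-Ar-3,4-O-BDA-α-D-mannopyranoside
Product: 26 methyl 2-O-Ar-6-deoxy-6-iodo-3,4-O-BDA-α-D-mannopyranoside
Conditions: I2, PPh3, imidazole, toluene, 60 °C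
Reagents that add atoms: iodine II
Why: Garegg–Samuelsson (Appel-type) iodination converts the only free, primary hydroxyl group by SN2 displacement of its alkoxyphosphonium ion.

**Step 15**
Reactants: 26 methyl 2-O-Ar-6-deoxy-6-iodo-3,4-O-BDA-α-D-mannopyranoside
Product: 27 methyl 2-O-Ar-6-deoxy-3,4-O-BDA-α-D-lyxo-hex-5-enopyranoside
Conditions: DBU, THF, reflux
Reagents that add atoms: none
Why: E2 dehydroiodination with an amidine base gives the exocyclic enol ether because sugar H5 is the only β-hydrogen.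

**Step 16**
Reactants: 27 methyl 2-O-Ar-6-deoxy-3,4-O-BDA-α-D-lyxo-hex-5-enopyranoside
Product: 28 Ferrier ketol (cyclohexanone with C5=O, C4a H2, axial C8a–OH trans to the axial C8–OAr, C8–OAr cis to O7, O6/O7 trans-diequatorial in the BDA acetal)
Conditions: Hg(OCOCF3)2 (10 mol %), acetone–H2O, rt
Reagents that add atoms: water O
Why: In the Ferrier carbocyclisation, oxymercuration of the enol ether, loss of methanol and intramolecular aldol addition of the C4a mercury enolate to the sugar C1 aldehyde close C4a–C8a through a chair that puts the new C8a hydroxyl group axial and trans to O7, the usual outcome for this sugar C3 configuration.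

**Step 17**
Reactants: 28 Ferrier ketol
Product: 29 1,3-anti diol (as 28, with an equatorial C5–OH trans to O6 and anti to C8a–OH)
Conditions: Me4NBH(OAc)3, MeCN–AcOH, −20 °C
Reagents that add atoms: none
Why: In the Saksena–Evans reduction the axial C8a–OH binds boron and delivers hydride to the same face of the C5 ketone, which sets the equatorial C5–OH of the target, while the chromone carbonyl is not attacked by this mild hydride.

**Step 18**
Reactants: 29 1,3-anti diol
Product: 30 C5 TBS ether of 29 (C8a–OH free)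
Conditions: TBSCl, imidazole, DMF, 0 °C
Reagents that add atoms: tert-butyl(chloro)dimethylsilane CC(C)(C)[Si](C)(C)Cl
Why: Site-selective silylation favours the equatorial C5–OH over the axial C8a–OH, which suffers 1,3-diaxial hindrance and sits next to the aryloxy-bearing C8.

**Step 19**
Reactants: 30 C5 TBS ether of 29
Product: 31 C8a ketone (2-aryloxycyclohexanone with C8–OAr, 6,7-O-BDA and C5–OTBS)
Conditions: Dess–Martin periodinane, CH2Cl2, 0 °C to rt
Reagents that add atoms: none
Why: Dess–Martin oxidation is base-free and converts the remaining alcohol into the ketone without epimerising the α-aryloxy centre C8 or eliminating a β-oxygen.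

**Step 20**
Reactants: 32 4-phenylbut-1-yne
Product: 34 5-phenylpent-2-ynal, via lithium acetylide 33 (not isolated)
Conditions: n-BuLi, THF, −78 °C; DMF, −78 to 0 °C; poured into cold 1 M HCl
Reagents that add atoms: N,N-dimethylformamide CN(C)C=O
Why: Formylation of the lithium acetylide with DMF gives the ynal, and the acidic quench keeps dimethylamine protonated so that it cannot add to the triple bond.

**Step 21**
Reactants: 31 C8a ketone; 34 5-phenylpent-2-ynal
Product: 36 aldol adduct (31 bearing CH(OH)C≡CCH2CH2Ph on C4a, mixture at C4a and C4), via dicyclohexylboron enolate 35 (not isolated)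
Conditions: Cy2BCl (2.5 equiv), Et3N, Et2O, −78 to 0 °C; 34, −78 to −20 °C; MeOH, pH 7 buffer, H2O2, 0 °C
Reagents that add atoms: none
Why: In this boron-mediated aldol addition Cy2BCl/Et3N enolises ketones but not vinylogous esters and does so at the less hindered, non-oxygenated C4a, the amine base leaves C8 and the CH2 next to C2' alone, a boron enolate does not expel the β-silyloxy group at low temperature, and both new stereocentres are erased in step 22.

**Step 22**
Reactants: 36 aldol adduct
Product: 38 5-O-TBS-6,7-O-BDA-8-OAr-2-(2-phenylethyl)-5,6,7,8-tetrahydro-4H-chromen-4-one (configuration as in 39), via ynedione 37 (not isolated)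
Conditions: Dess–Martin periodinane (1.1 equiv), CH2Cl2, 0 °C to rt; filtration; DMAP (20 mol %), CH2Cl2, rt
Reagents that add atoms: none
Why: Dess–Martin oxidation gives the enolised 2-alkynoyl ketone 37, whose enol oxygen on C8a adds to the ynone in a 6-endo-dig oxa-Michael closure under nucleophilic catalysis, the way acetylenic β-diketones and ortho-alkynoylphenols close to 4-pyranones, forming O1–C2.

**Step 23**
Reactants: 38 protected tetrahydrochromone
Product: 39 (5S,6R,7S,8S)-5,6,7-trihydroxy-8-{[7-methoxy-4-oxo-2-(2-phenylethyl)-4H-chromen-6-yl]oxy}-2-(2-phenylethyl)-5,6,7,8-tetrahydro-4H-chromen-4-one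
Conditions: TFA–H2O (9:1), 0 °C to rt; evaporation, MeOH
Reagents that add atoms: none
Why: Aqueous acid hydrolysis cleaves the diacetal and the silyl ether in one operation, and C5 and C8 do not ionise because they sit on an electron-poor, protonated pyranone, so all four stereocentres are kept.

**Compound list**
1 | methyl α-D-mannopyranoside | O[C@@H]1[C@@H](OC)O[C@H](CO)[C@@H](O)[C@@H]1O | starting material
2 | methyl 3,4-O-[(2S,3S)-2,3-dimethoxybutane-2,3-diyl]-α-D-mannopyranoside | O[C@@H]1[C@@H](OC)O[C@H](CO)[C@H]2O[C@](C)(OC)[C@@](C)(OC)O[C@H]12 | intermediate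
3 | methyl 6-O-TBDPS-3,4-O-BDA-α-D-mannopyranoside | O[C@@H]1[C@@H](OC)O[C@H](CO[Si](c3ccccc3)(c3ccccc3)C(C)(C)C)[C@H]2O[C@](C)(OC)[C@@](C)(OC)O[C@H]12 | intermediate
4 | trichloroethylene | ClC=C(Cl)Cl | starting material
5 | dichloroacetylene | ClC#CCl | intermediate
6 | methyl 2-O-[(E)-1,2-dichlorovinyl]-6-O-TBDPS-3,4-O-BDA-α-D-mannopyranoside | Cl/C=C(Cl)\O[C@@H]1[C@@H](OC)O[C@H](CO[Si](c3ccccc3)(c3ccccc3)C(C)(C)C)[C@H]2O[C@](C)(OC)[C@@](C)(OC)O[C@H]12 | intermediate
7 | methyl 2-O-(chloroethynyl)-6-O-TBDPS-3,4-O-BDA-α-D-mannopyranoside | ClC#CO[C@@H]1[C@@H](OC)O[C@H](CO[Si](c3ccccc3)(c3ccccc3)C(C)(C)C)[C@H]2O[C@](C)(OC)[C@@](C)(OC)O[C@H]12 | intermediate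
8 | methyl 2-O-(lithioethynyl)-6-O-TBDPS-3,4-O-BDA-α-D-mannopyranoside | [Li]C#CO[C@@H]1[C@@H](OC)O[C@H](CO[Si](c3ccccc3)(c3ccccc3)C(C)(C)C)[C@H]2O[C@](C)(OC)[C@@](C)(OC)O[C@H]12 | intermediate
9 | methyl 2-O-ethynyl-6-O-TBDPS-3,4-O-BDA-α-D-mannopyranoside | C#CO[C@@H]1[C@@H](OC)O[C@H](CO[Si](c3ccccc3)(c3ccccc3)C(C)(C)C)[C@H]2O[C@](C)(OC)[C@@](C)(OC)O[C@H]12 | intermediate
10 | kojic acid, 5-hydroxy-2-(hydroxymethyl)-4H-pyran-4-one | OCc1cc(=O)c(O)co1 | starting material
11 | 5-(benzyloxy)-2-(hydroxymethyl)-4H-pyran-4-one | OCc1cc(=O)c(OCc2ccccc2)co1 | intermediate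
12 | 5-(benzyloxy)-4-oxo-4H-pyran-2-carbaldehyde | O=Cc1cc(=O)c(OCc2ccccc2)co1 | intermediate
13 | benzyltriphenylphosphonium bromide | [Br-].c1ccc(C[P+](c2ccccc2)(c2ccccc2)c2ccccc2)cc1 | starting material
14 | benzylidenetriphenylphosphorane | c1ccc(C=P(c2ccccc2)(c2ccccc2)c2ccccc2)cc1 | intermediate
15 | 5-(benzyloxy)-2-(2-phenylethenyl)-4H-pyran-4-one (E/Z mixture) | O=c1cc(C=Cc2ccccc2)occ1OCc1ccccc1 | intermediate
16 | 5-hydroxy-2-(2-phenylethyl)-4H-pyran-4-one | O=c1cc(CCc2ccccc2)occ1O | intermediate
17 | formaldehyde | C=O | starting material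
18 | 3-hydroxy-2-(hydroxymethyl)-6-(2-phenylethyl)-4H-pyran-4-one | OCc1oc(CCc2ccccc2)cc(=O)c1O | intermediate
19 | 3-hydroxy-4-oxo-6-(2-phenylethyl)-4H-pyran-2-carbaldehyde | O=Cc1oc(CCc2ccccc2)cc(=O)c1O | intermediate
20 | methoxyacetyl chloride | COCC(=O)Cl | starting material
21 | 2-formyl-4-oxo-6-(2-phenylethyl)-4H-pyran-3-yl methoxyacetate | COCC(=O)Oc1c(C=O)oc(CCc2ccccc2)cc1=O | intermediate
22 | 3-methoxy-6-(2-phenylethyl)pyrano[3,2-b]pyran-2,8-dione | COC1=CC2=C(OC1=O)C(=O)C=C(CCc1ccccc1)O2 | intermediate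
23 | bridged lactone, the 2-oxabicyclo[2.2.2]octa-5,7-dien-3-one from addition of 9 across C3 and C8a of 22 (both bridgehead diastereomers) | COC12C=C3OC(CCc4ccccc4)=CC(=O)C3(OC1=O)C=C2O[C@@H]1[C@@H](OC)O[C@H](CO[Si](c3ccccc3)(c3ccccc3)C(C)(C)C)[C@H]2O[C@](C)(OC)[C@@](C)(OC)O[C@H]12 | intermediate
24 | methyl 2-O-[7-methoxy-4-oxo-2-(2-phenylethyl)-4H-chromen-6-yl]-6-O-TBDPS-3,4-O-BDA-α-D-mannopyranoside | COc1cc2oc(CCc3ccccc3)cc(=O)c2cc1O[C@@H]1[C@@H](OC)O[C@H](CO[Si](c3ccccc3)(c3ccccc3)C(C)(C)C)[C@H]2O[C@](C)(OC)[C@@](C)(OC)O[C@H]12 | intermediate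
25 | methyl 2-O-Ar-3,4-O-BDA-α-D-mannopyranoside | COc1cc2oc(CCc3ccccc3)cc(=O)c2cc1O[C@@H]1[C@@H](OC)O[C@H](CO)[C@H]2O[C@](C)(OC)[C@@](C)(OC)O[C@H]12 | intermediate
26 | methyl 2-O-Ar-6-deoxy-6-iodo-3,4-O-BDA-α-D-mannopyranoside | COc1cc2oc(CCc3ccccc3)cc(=O)c2cc1O[C@@H]1[C@@H](OC)O[C@H](CI)[C@H]2O[C@](C)(OC)[C@@](C)(OC)O[C@H]12 | intermediate
27 | methyl 2-O-Ar-6-deoxy-3,4-O-BDA-α-D-lyxo-hex-5-enopyranoside | COc1cc2oc(CCc3ccccc3)cc(=O)c2cc1O[C@@H]1[C@@H](OC)OC(=C)[C@H]2O[C@](C)(OC)[C@@](C)(OC)O[C@H]12 | intermediate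
28 | Ferrier ketol (C5 ketone, C4a H2, axial C8a–OH trans to axial C8–OAr, 6,7-O-BDA) | COc1cc2oc(CCc3ccccc3)cc(=O)c2cc1O[C@@H]1[C@@H](O)CC(=O)[C@H]2O[C@](C)(OC)[C@@](C)(OC)O[C@H]12 | intermediate
29 | 1,3-anti diol (equatorial C5–OH trans to O6, axial C8a–OH) | COc1cc2oc(CCc3ccccc3)cc(=O)c2cc1O[C@@H]1[C@@H](O)C[C@H](O)[C@H]2O[C@](C)(OC)[C@@](C)(OC)O[C@H]12 | intermediate
30 | C5 TBS ether of 29 | COc1cc2oc(CCc3ccccc3)cc(=O)c2cc1O[C@@H]1[C@@H](O)C[C@H](O[Si](C)(C)C(C)(C)C)[C@H]2O[C@](C)(OC)[C@@](C)(OC)O[C@H]12 | intermediate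
31 | C8a ketone | COc1cc2oc(CCc3ccccc3)cc(=O)c2cc1O[C@@H]1C(=O)C[C@H](O[Si](C)(C)C(C)(C)C)[C@H]2O[C@](C)(OC)[C@@](C)(OC)O[C@H]12 | intermediate
32 | 4-phenylbut-1-yne | C#CCCc1ccccc1 | starting material
33 | (4-phenylbut-1-yn-1-yl)lithium | [Li]C#CCCc1ccccc1 | intermediate
34 | 5-phenylpent-2-ynal | O=CC#CCCc1ccccc1 | intermediate
35 | dicyclohexylboron enolate of 31 (C8a–O–B, C8a=C4a) | COc1cc2oc(CCc3ccccc3)cc(=O)c2cc1O[C@@H]1C(OB(C3CCCCC3)C3CCCCC3)=C[C@H](O[Si](C)(C)C(C)(C)C)[C@H]2O[C@](C)(OC)[C@@](C)(OC)O[C@H]12 | intermediate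
36 | aldol adduct (C4a–CH(OH)C≡CCH2CH2Ph, mixture at C4a and C4) | COc1cc2oc(CCc3ccccc3)cc(=O)c2cc1O[C@@H]1C(=O)C(C(O)C#CCCc3ccccc3)[C@H](O[Si](C)(C)C(C)(C)C)[C@H]2O[C@](C)(OC)[C@@](C)(OC)O[C@H]12 | intermediate
37 | ynedione (C4a-(5-phenylpent-2-ynoyl) derivative of 31, enolised) | COc1cc2oc(CCc3ccccc3)cc(=O)c2cc1O[C@@H]1C(=O)C(C(=O)C#CCCc3ccccc3)[C@H](O[Si](C)(C)C(C)(C)C)[C@H]2O[C@](C)(OC)[C@@](C)(OC)O[C@H]12 | intermediate
38 | 5-O-TBS-6,7-O-BDA-8-OAr-2-(2-phenylethyl)-5,6,7,8-tetrahydro-4H-chromen-4-one | COc1cc2oc(CCc3ccccc3)cc(=O)c2cc1O[C@@H]1c2oc(CCc3ccccc3)cc(=O)c2[C@H](O[Si](C)(C)C(C)(C)C)[C@H]2O[C@](C)(OC)[C@@](C)(OC)O[C@H]12 | intermediate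
39 | CNP0125425.2, (5S,6R,7S,8S)-5,6,7-trihydroxy-8-{[7-methoxy-4-oxo-2-(2-phenylethyl)-4H-chromen-6-yl]oxy}-2-(2-phenylethyl)-5,6,7,8-tetrahydro-4H-chromen-4-one | COc1cc2oc(CCc3ccccc3)cc(=O)c2cc1O[C@@H]1c2oc(CCc3ccccc3)cc(=O)c2[C@H](O)[C@@H](O)[C@@H]1O | target

**Total step count:** 23.
**Longest linear sequence:** 18 steps (10 to 39 through steps 5–12, 13–19 and 21–23).

**Steps most likely to fail**

**Step 12.**
- The two donors on the diene (the C3 methoxy group and O5) may slow the cycloaddition so far that retro-ene fragmentation or adventitious hydration of the ynol ether overtakes it.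
- The C8 carbonyl on C8a and the methoxy group on C3 polarise the diene against the lactone. Simple frontier-orbital reasoning suggests that these effects could outweigh the lactone bias. Regiochemical leakage (terminal carbon bonding to C3) or conjugate attack at C4 may therefore compete.
- Fallback, from alcohol 3: the C6'–O8 bond would be made by cross-coupling instead of ring construction.
  - Claisen condensation of commercial 1-(5-bromo-2-hydroxy-4-methoxyphenyl)ethanone with ethyl 3-phenylpropanoate (NaH, THF) would give 1-(5-bromo-2-hydroxy-4-methoxyphenyl)-5-phenylpentane-1,3-dione F1.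
  - Cyclodehydration (HCl, AcOH) would give 6-bromo-7-methoxy-2-(2-phenylethyl)-4H-chromen-4-one F2.
  - Buchwald–Hartwig-type etherification of F2 with 3 (Pd2(dba)3, t-BuBrettPhos, Cs2CO3, toluene, 90 °C, retention at sugar C2) comes back to the route at 24.

**Step 21.**
- Enolisation may stray towards C8, with loss of the C8 configuration or β-elimination.
- The basic chromone carbonyl may sequester the boron reagent.
- The CH2 next to C2' may be deprotonated.
- The adduct may revert on work-up.
- Fallback, from ketone 31: direct C-acylation at the diketone oxidation level replaces aldol addition plus oxidation.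
  - Carboxylation of 33 (CO2) would give 5-phenylpent-2-ynoic acid F3.
  - Activation with 1H-benzotriazole and SOCl2 would give 1-(1H-benzotriazol-1-yl)-5-phenylpent-2-yn-1-one F4.
  - Soft enolisation of 31 with MgBr2·OEt2 and i-Pr2NEt in CH2Cl2 follows. Magnesium chelated between the ketone oxygen and O8 singles out this carbonyl group.
  - Crossed Claisen-type acylation by F4 then comes back to the route at 37, which closes to 38 with DMAP as in step 22.

**Step 11.**
- The α-methoxy ester is a weak carbon acid, so ring closure may lag behind acyl transfer, hydrolysis of the enol ester or ketene dimerisation.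
- Fallback, from hydroxy aldehyde 19: the C3=C4 bond would be made by an intramolecular Horner–Wadsworth–Emmons reaction.
  - Saponification (LiOH) of commercial methyl 2-(dimethoxyphosphoryl)-2-methoxyacetate would give 2-(dimethoxyphosphoryl)-2-methoxyacetic acid F5.
  - Esterification of 19 (EDC, DMAP) would give 2-formyl-4-oxo-6-(2-phenylethyl)-4H-pyran-3-yl 2-(dimethoxyphosphoryl)-2-methoxyacetate F6.
  - LiCl and DBU in MeCN would close the ring, whose size enforces the required alkene geometry, and this comes back to the route at 22.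

**Further compounds**
F1 | step 12 | 1-(5-bromo-2-hydroxy-4-methoxyphenyl)-5-phenylpentane-1,3-dione | COc1cc(O)c(cc1Br)C(=O)CC(=O)CCc1ccccc1
F2 | step 12 | 6-bromo-7-methoxy-2-(2-phenylethyl)-4H-chromen-4-one | COc1cc2oc(CCc3ccccc3)cc(=O)c2cc1Br
F3 | step 21 | 5-phenylpent-2-ynoic acid | OC(=O)C#CCCc1ccccc1
F4 | step 21 | 1-(1H-benzotriazol-1-yl)-5-phenylpent-2-yn-1-one | O=C(C#CCCc1ccccc1)n1nnc2ccccc12
F5 | step 11 | 2-(dimethoxyphosphoryl)-2-methoxyacetic acid | COC(C(=O)O)P(=O)(OC)OC
F6 | step 11 | 2-formyl-4-oxo-6-(2-phenylethyl)-4H-pyran-3-yl 2-(dimethoxyphosphoryl)-2-methoxyacetate | COC(C(=O)Oc1c(C=O)oc(CCc2ccccc2)cc1=O)P(=O)(OC)OC
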